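**Retrosynthetic overview**

1. Target 18 comes from E-stilbene-2-carboxylic acid 17 by one hydrogenation that saturates the C=C bond and removes both O-benzyl groups.
2. 17 comes from aryl iodide 14 and lactone 7: the bond between the ring-B carbon para to the diaryl-ether oxygen and the bridge CH2 next to it is made by a one-flask lactone unzipping/Mizoroki–Heck arylation.
3. Enabling feature: on ring D (the salicylic acid ring) the carboxyl carbon is ortho to the CH2CH2 bridge, so the carboxyl oxygen and the bridge carbon bound to ring B can be tied into a six-membered δ-lactone (isochroman-1-one). Its ring-D-benzylic C4–H is acidic, and E1cB opening turns the O–CH2 carbon into a vinyl terminus while freeing the carboxylate.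
4. 7 comes from methyl 2-hydroxy-4-methoxy-6-methylbenzoate (O-benzylation, then lateral lithiation/formaldehyde/lactonisation). 14 comes from 4-benzyloxystyrene and 3-bromo-5-methoxyphenol (hydroboration/B-alkyl Suzuki), then Chan–Lam arylation with 4-iodophenylboronic acid.
5. Rings: all four benzene rings are bought; the only ring formed is the temporary lactone (step 2), which is opened again in step 5.

Key step: step 5

Remark: the target has no stereocentre and no stereogenic double bond, so it is a single achiral compound and no enantiocontrol is needed; the E double bond of 17 is transient and is removed in step 6.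

**Route**

Step 1
Reactants: 1 methyl 2-hydroxy-4-methoxy-6-methylbenzoate (sparassol); 2 benzyl bromide
Product: 3 methyl 2-(benzyloxy)-4-methoxy-6-methylbenzoate
Conditions: BnBr (1.2 equiv), K2CO3 (2 equiv), DMF, 60 °C
Reagents that add atoms: benzyl bromide, BrCc1ccccc1
Why: Williamson etherification of the hydrogen-bonded 2-OH should proceed cleanly with carbonate in DMF, while the methyl ester and the aryl methyl ether are inert.

Step 2
Reactants: 3 methyl 2-(benzyloxy)-4-methoxy-6-methylbenzoate; 4 formaldehyde (monomer, from cracked paraformaldehyde)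
Product: 7 8-(benzyloxy)-6-methoxy-3,4-dihydro-1H-isochromen-1-one (8-benzyloxy-6-methoxyisochroman-1-one), via benzylic lithium species 5 (not isolated), via lithium alkoxide 6 (not isolated)
Conditions: LDA (1.05 equiv), THF, −78 °C; CH2O (gas), −78 → 0 °C; 1 M HCl
Reagents that add atoms: formaldehyde, C=O
Why: Lateral lithiation of the o-toluate gives the ester-stabilised benzylic anion, which should add to formaldehyde, and the resulting alkoxide should close onto the neighbouring methyl ester with loss of methoxide, the standard o-toluate route to 3,4-dihydroisocoumarins.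

Step 3
Reactants: 8 1-(benzyloxy)-4-vinylbenzene (4-benzyloxystyrene); 9 9-borabicyclo[3.3.1]nonane (9-BBN); 10 3-bromo-5-methoxyphenol
Product: 12 3-{2-[4-(benzyloxy)phenyl]ethyl}-5-methoxyphenol, via B-alkyl-9-BBN adduct 11 (not isolated)
Conditions: 9-BBN (0.5 M in THF), 0 °C → rt; then 10, PdCl2(dppf) (5 mol %), aq. K3PO4 (3 equiv), THF/DMF, 60 °C
Reagents that add atoms: none
Why: Anti-Markovnikov hydroboration places boron on the terminal carbon of the styrene, and the B-alkyl Suzuki–Miyaura coupling should transfer this primary alkyl group to the aryl bromide, with the free phenol carried as its phenoxide in the aqueous base.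

Step 4
Reactants: 12 3-{2-[4-(benzyloxy)phenyl]ethyl}-5-methoxyphenol; 13 4-iodophenylboronic acid
Product: 14 1-{2-[4-(benzyloxy)phenyl]ethyl}-3-(4-iodophenoxy)-5-methoxybenzene
Conditions: 13 (2 equiv), Cu(OAc)2 (2 equiv), pyridine (5 equiv), 4 Å MS, CH2Cl2, air, rt
Reagents that add atoms: 4-iodophenylboronic acid, OB(O)c1ccc(I)cc1
Why: Chan–Lam oxidative O-arylation runs at room temperature, where the C–I bond is not touched by copper, so the diaryl ether and the iodide needed for the key step should be installed together.

Step 5
Reactants: 7 8-(benzyloxy)-6-methoxy-3,4-dihydro-1H-isochromen-1-one; 14 1-{2-[4-(benzyloxy)phenyl]ethyl}-3-(4-iodophenoxy)-5-methoxybenzene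
Product: 17 (E)-2-(benzyloxy)-6-{2-[4-(3-{2-[4-(benzyloxy)phenyl]ethyl}-5-methoxyphenoxy)phenyl]ethenyl}-4-methoxybenzoic acid, via C4-lithiated lactone 15 (not isolated), via lithium 2-(benzyloxy)-4-methoxy-6-vinylbenzoate 16 (not isolated)
Conditions: 7, LDA (1.1 equiv), THF, −78 → 0 °C; then 14, Pd(OAc)2 (5 mol %), P(o-tol)3 (10 mol %), K2CO3 (2 equiv), DMF, 80 °C (sealed); 1 M HCl work-up
Reagents that add atoms: none
Why: LDA removes a C4–H of lactone 7 (benzylic to ring D and conjugated through the ring with the lactone carbonyl, the same anion type as a laterally lithiated o-toluate), and anion 15 expels the carboxylate from C3 in an E1cB β-elimination (the stereoelectronically allowed reverse of a 6-endo-trig closure), so the lactone O–CH2 carbon becomes the terminal carbon of a vinyl group in carboxylate 16. Oxidative addition of Pd(0) into the C–I bond of 14, syn-carbopalladation of the vinyl group with aryl transfer to its unsubstituted terminus, and syn-β-hydride elimination then complete a Mizoroki–Heck arylation that forms the bond between the ring-B carbon para to the diaryl-ether oxygen and the bridge carbon. The closest known reaction types are the base-induced β-elimination of β-acyloxy carbanions (ring-opening of 3,4-dihydroisocoumarins to 2-alkenylbenzoic acids) and Heck couplings of vinylarenes that carry a free carboxylate. No ring is closed and no stereocentre is formed; the E geometry expected from syn-insertion/syn-elimination does not matter because the double bond is saturated in step 6. The step needs terminal rather than internal arylation of the alkene, which the neutral Pd/aryl iodide/monophosphine pathway and the ortho-substituted styrene should secure, and it needs reaction at a single carbon–halogen bond, of which 14 has only one; benzyl and methyl ethers should survive LDA at low temperature and Pd(0) at 80 °C.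

Step 6
Reactants: 17 (E)-2-(benzyloxy)-6-{2-[4-(3-{2-[4-(benzyloxy)phenyl]ethyl}-5-methoxyphenoxy)phenyl]ethenyl}-4-methoxybenzoic acid
Product: 18 2-hydroxy-6-{2-[4-(3-[2-(4-hydroxyphenyl)ethyl]-5-methoxyphenoxy)phenyl]ethyl}-4-methoxybenzoic acid (target)
Conditions: H2 (1 atm), 10 % Pd/C, EtOAc/MeOH, rt
Reagents that add atoms: none
Why: Heterogeneous catalytic hydrogenation should saturate the stilbene double bond and hydrogenolyse both benzyl aryl ethers in the same operation, while the diaryl ether, the methyl ethers and the carboxylic acid are stable under these conditions.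

**Compound list**

1 | methyl 2-hydroxy-4-methoxy-6-methylbenzoate (sparassol) | COC(=O)c1c(C)cc(OC)cc1O | starting material
2 | benzyl bromide | BrCc1ccccc1 | starting material
3 | methyl 2-(benzyloxy)-4-methoxy-6-methylbenzoate | COC(=O)c1c(C)cc(OC)cc1OCc1ccccc1 | intermediate
4 | formaldehyde (from paraformaldehyde) | C=O | starting material
5 | lithium [3-(benzyloxy)-5-methoxy-2-(methoxycarbonyl)phenyl]methanide (benzylic lithium species) | [Li+].[CH2-]c1cc(OC)cc(OCc2ccccc2)c1C(=O)OC | intermediate (not isolated)
6 | lithium 2-[3-(benzyloxy)-5-methoxy-2-(methoxycarbonyl)phenyl]ethanolate | [Li+].[O-]CCc1cc(OC)cc(OCc2ccccc2)c1C(=O)OC | intermediate (not isolated)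
7 | 8-(benzyloxy)-6-methoxy-3,4-dihydro-1H-isochromen-1-one | O=C1OCCc2cc(OC)cc(OCc3ccccc3)c21 | intermediate
8 | 1-(benzyloxy)-4-vinylbenzene | C=Cc1ccc(OCc2ccccc2)cc1 | starting material
9 | 9-borabicyclo[3.3.1]nonane (9-BBN) | B1C2CCCC1CCC2 | starting material
10 | 3-bromo-5-methoxyphenol | COc1cc(O)cc(Br)c1 | starting material
11 | 9-{2-[4-(benzyloxy)phenyl]ethyl}-9-borabicyclo[3.3.1]nonane | C(Cc1ccc(OCc2ccccc2)cc1)B1C2CCCC1CCC2 | intermediate (not isolated)
12 | 3-{2-[4-(benzyloxy)phenyl]ethyl}-5-methoxyphenol | COc1cc(O)cc(CCc2ccc(OCc3ccccc3)cc2)c1 | intermediate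
13 | 4-iodophenylboronic acid | OB(O)c1ccc(I)cc1 | starting material
14 | 1-{2-[4-(benzyloxy)phenyl]ethyl}-3-(4-iodophenoxy)-5-methoxybenzene | COc1cc(CCc2ccc(OCc3ccccc3)cc2)cc(Oc2ccc(I)cc2)c1 | intermediate
15 | lithium 8-(benzyloxy)-6-methoxy-1-oxo-3,4-dihydro-1H-isochromen-4-ide (C4-lithiated lactone) | [Li+].O=C1OC[CH-]c2cc(OC)cc(OCc3ccccc3)c21 | intermediate (not isolated)
16 | lithium 2-(benzyloxy)-4-methoxy-6-vinylbenzoate | [Li+].[O-]C(=O)c1c(C=C)cc(OC)cc1OCc1ccccc1 | intermediate (not isolated)
17 | (E)-2-(benzyloxy)-6-{2-[4-(3-{2-[4-(benzyloxy)phenyl]ethyl}-5-methoxyphenoxy)phenyl]ethenyl}-4-methoxybenzoic acid | COc1cc(CCc2ccc(OCc3ccccc3)cc2)cc(Oc2ccc(/C=C/c3cc(OC)cc(OCc4ccccc4)c3C(=O)O)cc2)c1 | intermediate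
18 | 2-hydroxy-6-{2-[4-(3-[2-(4-hydroxyphenyl)ethyl]-5-methoxyphenoxy)phenyl]ethyl}-4-methoxybenzoic acid | COc1cc(CCc2ccc(O)cc2)cc(Oc2ccc(CCc3cc(OC)cc(O)c3C(=O)O)cc2)c1 | target

**Step count and risks**

Total step count: 6. Longest linear sequence: 4 steps (1, 2, 5, 6 or 3, 4, 5, 6).

Steps most likely to fail:

Step 5. During the unzipping, attack of base or of the C4 anion on a lactone carbonyl may compete with elimination. In the Heck stage, palladium-mediated protodecarboxylation of the electron-rich, doubly ortho-substituted benzoate, arylation at the internal alkene carbon, or oligomerisation of the electron-rich styrene may erode the coupling. The fallback sets out from 7 and 14 and comes back to the route at 18; it replaces the Heck coupling of a free carboxylate by an sp3–sp2 coupling of an ester. Lactone 7 is opened with LDA as before, and carboxylate 16 is alkylated in the same flask with benzyl bromide 2 (DMF, rt) to give benzyl 2-(benzyloxy)-4-methoxy-6-vinylbenzoate F1. Hydroboration of F1 with 9-BBN 9 (THF, rt) should give benzyl 2-(benzyloxy)-6-[2-(9-borabicyclo[3.3.1]nonan-9-yl)ethyl]-4-methoxybenzoate F2. B-alkyl Suzuki–Miyaura coupling of F2 with 14 (PdCl2(dppf), aq. K3PO4, THF/DMF, 60 °C) should give the saturated tribenzyl compound benzyl 2-(benzyloxy)-6-{2-[4-(3-{2-[4-(benzyloxy)phenyl]ethyl}-5-methoxyphenoxy)phenyl]ethyl}-4-methoxybenzoate F3. Hydrogenolysis of F3 (H2, Pd/C, EtOAc/MeOH) removes all three benzyl groups and should give 18.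

Step 2. Over-hydroxymethylation by excess formaldehyde, self-condensation of the lithiated toluate on warming, or premature base-induced unzipping of the newly formed lactone may lower the return. The fallback sets out from 3 and comes back at 7; it brings in the extra carbon at the acid oxidation level and then reduces it. Lateral lithiation of 3 (LDA, THF, −78 °C) followed by CO2 should give 2-[3-(benzyloxy)-5-methoxy-2-(methoxycarbonyl)phenyl]acetic acid F4. Chemoselective reduction of the carboxylic acid with BH3·SMe2 (THF, 0 °C → rt) should give methyl 2-(benzyloxy)-6-(2-hydroxyethyl)-4-methoxybenzoate F5, which should lactonise with catalytic p-TsOH in warm toluene to 7.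

Step 4. Slow transmetalation to copper may let protodeboronation and oxidative homocoupling of the boronic acid consume the aryl donor before the phenol is arylated. The fallback sets out from 12 and comes back at 14; it replaces the oxidative coupling of an aryl nucleophile by an Ullmann-type coupling of an aryl electrophile. Phenol 12 is heated with an excess of 1,4-diiodobenzene (4 equiv), CuI (10 mol %), picolinic acid (20 mol %) and K3PO4 in DMSO at 80–90 °C; the excess of the diiodide should suppress double etherification and give 14 directly, so no new compound arises (F0).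

**Further compounds**

F1 | step 5 | benzyl 2-(benzyloxy)-4-methoxy-6-vinylbenzoate | C=Cc1cc(OC)cc(OCc2ccccc2)c1C(=O)OCc1ccccc1
F2 | step 5 | benzyl 2-(benzyloxy)-6-[2-(9-borabicyclo[3.3.1]nonan-9-yl)ethyl]-4-methoxybenzoate | COc1cc(CCB2C3CCCC2CCC3)c(C(=O)OCc2ccccc2)c(OCc2ccccc2)c1
F3 | step 5 | benzyl 2-(benzyloxy)-6-{2-[4-(3-{2-[4-(benzyloxy)phenyl]ethyl}-5-methoxyphenoxy)phenyl]ethyl}-4-methoxybenzoate | COc1cc(CCc2ccc(OCc3ccccc3)cc2)cc(Oc2ccc(CCc3cc(OC)cc(OCc4ccccc4)c3C(=O)OCc3ccccc3)cc2)c1
F4 | step 2 | 2-[3-(benzyloxy)-5-methoxy-2-(methoxycarbonyl)phenyl]acetic acid | COC(=O)c1c(CC(=O)O)cc(OC)cc1OCc1ccccc1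
F5 | step 2 | methyl 2-(benzyloxy)-6-(2-hydroxyethyl)-4-methoxybenzoate | COC(=O)c1c(CCO)cc(OC)cc1OCc1ccccc1
F0 | step 4 | none | none
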